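## Structural features

The target is a C11 bicyclic hydroxy lactone esterified with palmitic acid. A cyclohexane ring (C3a, C4, C5, C6, C7, C7a) is fused along C3a–C7a to a butenolide ring (O1, C2, C3, C3a, C7a), and the C3=C3a double bond is exocyclic to the carbocycle. C4 is a gem-dimethyl quaternary carbon, C7a is a fully substituted carbon carrying a methyl group and the lactone oxygen O1, and C6 carries the palmitoyloxy group. The two stereocentres, C6 (S) and C7a (R), stand 1,3 to each other across the C7 methylene; the C6 oxygen is axial, cis to the C7a methyl and syn to the axial C4 methyl. The fragile points are the butenolide (opened by nucleophilic base), the secondary ester, and the tertiary C7a–O1 bond, which becomes a β-leaving group as soon as C6 is a carbonyl. The skeleton is easy, since nine of the eleven core carbons are present in ketoisophorone. The real difficulty is the absolute configuration of the oxygenated quaternary centre C7a and its relation to the remote C6 carbinol. The key step exploits the C6–C7–C7a–O1 array: at the C6 ketone level the C7a–O1 bond of the lactone ring opens and re-forms through an achiral monocyclic dienone acid, so C7a stays mobile until C6 is reduced and both centres can be fixed in one operation.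

## Logic of the disconnections

**11 to 9 and 10.** The acyl C–O bond of the ester on the C6 oxygen is cut. The C16 chain carries no stereochemistry and is best attached last, which leaves a compact C11 hydroxy lactone. The forward step must acylate an axial hydroxyl shielded by two syn-axial methyl groups, must not open the butenolide, and must leave the C6–O bond untouched so that the configuration is retained.

**9 to 8.** The C6–H bond and the C7a–O1 bond are cut together. Removing hydride from C6 gives the closed ketone 7, in which O1 is β to the carbonyl; cutting C7a–O1 as the reverse of a conjugate addition then gives 8, which has no stereocentre. Both stereocentres and the lactone ring are thereby traced to one achiral monocyclic acid. The forward step must re-form C7a–O1 reversibly, so that the two enantiomers of 7 exchange through 8, and must reduce only the 7aR form on one face of C6.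

**8 to 7 to 6.** Compound 8 is defined by the Z geometry of C3=C3a, which an olefination of a ketone flanked by two hindered carbons cannot be trusted to deliver. The geometry is therefore secured through the ring: 8 is traced to isolated racemic 7, because a carboxylate expelled from the lactone can only emerge cis to C7a. Compound 7 is traced to the E/Z mixture 6 by letting C3=C3a rotate under a radical isomerisation catalyst while acid closes whatever Z isomer is present. The gain is that no geometric control is needed earlier. The demand is that isomerisation and closure run in one flask, and that the later opening uses a base that eliminates and does not attack the acyl carbon.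

**6 to 4.** The C3=C3a double bond and the carboxyl group are traced, through the ester 5, to a propargylic carbinol: a 1,3-shift of oxygen turns C3a–OH plus C≡C–OEt into C3a=C3–CO2Et. The C6 carbonyl is masked again as a dioxolane. A tetrasubstituted alkene next to a quaternary carbon is replaced by a tertiary alcohol. The forward step needs acid that rearranges the ynol ether and removes the ketal, followed by ester hydrolysis.

**4 to 2 and 3.** The C3–C3a bond is cut. Compound 3 supplies C2 and C3 at the oxidation level of a carboxylic acid, and C3a is the only ring carbon that must gain a substituent. The forward addition must be 1,2 to a carbonyl flanked by a gem-dimethyl carbon and a methyl-bearing sp2 carbon, which calls for a slim sp nucleophile, and the other carbonyl must be masked.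

**2 to 1.** The dioxolane is removed. Compound 1 already holds the gem-dimethyl group, the future C7a methyl and both carbonyl carbons. The forward ketalisation must distinguish the two carbonyl groups; their steric difference is large and works in the needed direction.

## Other disconnections considered

**Alternative 1:** The cut is the C7–C7a bond of the carbocycle, leading to the achiral diketone A1 (4,4-dimethylheptane-2,6-dione), whose two acetonyl arms are homotopic. In the forward sense a chiral secondary amine of the proline type would convert one acetyl group into an enamine. Its terminal carbon (C7) would add to the other carbonyl carbon (C7a) in a 6-enolexo aldol closure. The product would be the hydroxy ketone A2 ((S)-3-hydroxy-3,5,5-trimethylcyclohexan-1-one), with the tertiary carbinol in the sense that corresponds to 7aR.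
- In its favour: a cheap symmetric precursor and a well-understood organocatalytic mechanism. The key step would make a C–C bond, the carbocycle and the oxygenated quaternary centre at once, and would leave the C6 carbonyl in place for a later substrate-controlled reduction.
- Against it here: A2 has an unactivated methylene at C3a, wedged between C4 and C7a, where the target needs an sp2 carbon bearing C3 and C2. A remote oxidation and a two-carbon annulation would still be required. A2 is also a β-hydroxy ketone that can revert to A1 by retro-aldol reaction, eroding enantiomeric purity, or lose water to the enone A3 (isophorone). Selection between two enantiotopic carbonyl faces with a ketone acceptor is a hard case for enamine catalysis.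
- Comparison: the alternative is the better on skeletal construction (a C–C bond and the six-membered ring, against a C–O bond and a five-membered ring) and on precedent (no new method). It is the equal in drawing chirality from an achiral precursor under catalyst control. It is the weaker on stereochemistry: one centre is set instead of two, and that centre is labile through the same β-relationship that the chosen plan turns to advantage. It is also the weaker on step economy, because C3a functionalisation, lactone annulation, reduction and acylation would follow, against one step after the chosen key step.

**Alternative 2:** The cuts are the C2–C3 and C3a–C7a bonds, with removal of O1 from between C2 and C7a; they lead to the alkynyl amide A4 ((4R)-4-(tert-butyldimethylsilyloxy)-N,N,2,6,6-pentamethyloct-7-ynamide). Forward, triflic anhydride and a hindered pyridine base would turn the amide of A4 into a keteniminium ion that adds (2+2) across the tethered terminal alkyne. The terminal alkyne carbon would bond to the iminium carbon and the internal one to the methyl-bearing carbon. Hydrolysis would give a bicyclic cyclobutenone, and Baeyer–Villiger oxidation would insert O1 between C2 and C7a with retention.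

One structural point needs correcting. The cyclobutenone that maps onto 11 has the silyl ether cis to the angular methyl and is the (1R,3S) isomer A5. The (1R,3R) epimer A6 has the two groups trans and belongs to the C6-epimeric series; it could serve only if the ester were introduced later with inversion at C6.
- In favour: two C–C bonds and two rings in one step, with polarity-controlled regiochemistry. The two C2 epimers of A4 converge through the planar keteniminium carbon. The sense of oxygen insertion should be reliable, because the quaternary carbon migrates in preference to the vinyl carbon.
- Against: the C6 stereocentre must be made beforehand, and C7a is then set only by 1,3-induction. A5 requires the silyloxy group to end up axial and syn to two axial methyl groups, opposite to the expected bias. An inverting esterification in the A6 series would have to occur at a carbon shielded on the incoming face by those same methyl groups. In addition the alkyne sits on a quaternary carbon, the four-membered enone is strained, and A4 needs a multistep asymmetric synthesis.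
- Comparison: the alternative is the better on bond construction in the key step and the equal or better on precedent, since both reaction types are established. The chosen plan is the better on stereocontrol, because both centres come from an achiral precursor in one catalyst-controlled step with substrate bias and catalyst aligned. It is also the better on step economy: seven steps from a commodity enedione with a single protecting-group operation, against a long synthesis of A4 followed by cyclisation, oxidation, desilylation and acylation.

**Alternative 3:** The cut is the bond between C7a and its methyl carbon, made as a C7a–CH2 bond to a bromoacetate held on the C6 oxygen. The precursor is A7 ((6S)-4,4-dimethyl-2-oxo-2,4,5,6,7,7a-hexahydro-1-benzofuran-6-yl bromoacetate), a butenolide with hydrogen at C7a. Forward, Cs2CO3 would deprotonate C7a to the aromatic 2-oxidofuran dienolate, whose γ-carbon C7a displaces bromide intramolecularly (6-exo-tet) to form the bridged bis-lactone A8. The bridging lactone would then be opened and the carboxymethyl group cut back to methyl by reductive decarboxylation.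
- In favour: the tether can reach C7a only from the face of the C6 oxygen, so the cis relation of the two centres is dictated by geometry. On this point the alternative is the better, because in the chosen plan that relation depends on enzyme and substrate bias agreeing. The C7a configuration of A7 is irrelevant because it passes through a planar dienolate, a convergence equal in kind to that of the chosen plan. γ-Alkylation of butenolide dienolates is a known reaction type.
- Against: the absolute configuration at C6 must come from elsewhere. A quaternary centre is made by SN2 attack of a hindered tertiary nucleophile while the base-labile bromoacetate is exposed to carbonate and to intermolecular alkylation. The carbon delivered is one too many, so the bridging lactone must be opened in the presence of the butenolide and a carboxyl carbon excised. A7 also needs its own enantioselective synthesis.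
- Comparison: the alternative is the better on relative stereocontrol and the equal or better on mechanistic precedent. It is the weaker on step economy (at least three operations after the key step plus the acylation, against one) and on atom economy, and it builds a ring that is absent from the target only to destroy it.

Key step: step 6

Remark: the ketoreductase of step 6 is specified by function (hydride from NADPH to the Re face of C6 of the 7aR form of 7) and is to be taken from a panel of available enzymes; 4 and 7 are racemic, 5 and 6 are E/Z mixtures, and 8 is achiral.

## Route

Step 1
Reactants: 1 ketoisophorone (2,6,6-trimethylcyclohex-2-ene-1,4-dione)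
Product: 2 7,9,9-trimethyl-1,4-dioxaspiro[4.5]dec-6-en-8-one
Conditions: ethylene glycol (1.2 equiv), p-toluenesulfonic acid monohydrate (2 mol %), toluene, reflux, Dean–Stark
Reagents that add atoms: ethylene glycol, OCCO
Why: Acid-catalysed ketalisation with azeotropic removal of water; in ketoisophorone numbering the C4 carbonyl is flanked by CH and CH2 and should react, whereas C1 lies between the quaternary C6 and the methyl-bearing C2 and should not, so the monoketal that masks the future C6 ketone of the target is expected.

Step 2
Reactants: 2 7,9,9-trimethyl-1,4-dioxaspiro[4.5]dec-6-en-8-one; 3 ethoxyacetylene (ethoxyethyne)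
Product: 4 (8RS)-8-(ethoxyethynyl)-7,9,9-trimethyl-1,4-dioxaspiro[4.5]dec-6-en-8-ol (racemic)
Conditions: 3 (1.4 equiv), n-BuLi (1.3 equiv), THF, −78 °C; then 2, −78 → −20 °C; sat. aq NH4Cl
Reagents that add atoms: none
Why: 1,2-Addition of an alkynyllithium (lithium ethoxyacetylide, made in the flask from 3) to a hindered, non-enolisable enone carbonyl; the rod-shaped nucleophile tolerates the flanking quaternary and methyl-bearing carbons and forms the future C3–C3a bond. The new carbinol centre is racemic and is removed in step 3.

Step 3
Reactants: 4 (8RS)-8-(ethoxyethynyl)-7,9,9-trimethyl-1,4-dioxaspiro[4.5]dec-6-en-8-ol
Product: 6 (2E)/(2Z)-2-(2,6,6-trimethyl-4-oxocyclohex-2-en-1-ylidene)acetic acid (mixture of geometric isomers), via ethyl ester 5 (not isolated)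
Conditions: H2SO4 (1 M aq, 0.3 equiv), THF, 0 °C → rt; then LiOH·H2O (4 equiv), 40 °C; then HCl (2 M aq) to pH 2, 0 °C
Reagents that add atoms: water, O; lithium hydroxide, [Li+].[OH-]
Why: Meyer–Schuster rearrangement of an ethoxyethynyl carbinol: protonation of the ynol ether gives a ketene oxonium ion, water adds and the tertiary allylic hydroxyl leaves, a net 1,3-oxygen shift to the conjugated ester 5, while the same acid hydrolyses the dioxolane; hydroxide then saponifies the ester by acyl substitution. The E/Z ratio does not matter because step 4 converges both isomers, and any 2Z acid that closes to 7 on acidification only anticipates step 4.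

Step 4
Reactants: 6 (2E)/(2Z)-2-(2,6,6-trimethyl-4-oxocyclohex-2-en-1-ylidene)acetic acid
Product: 7 (7aRS)-4,4,7a-trimethyl-5,7a-dihydro-1-benzofuran-2,6(4H,7H)-dione (racemic keto lactone)
Conditions: I2 (5 mol %), p-toluenesulfonic acid monohydrate (10 mol %), white LED, toluene, 40 °C; cold aq NaHCO3 wash; crystallisation
Reagents that add atoms: none
Why: Iodine-atom-catalysed E/Z isomerisation (reversible addition of an iodine atom to C3) coupled to Brønsted-acid-catalysed intramolecular oxa-Michael lactonisation: only the 2Z acid can reach C7a, and its 5-exo-trig closure removes it from the geometric equilibrium, so the mixture should converge on neutral 7, racemic because both faces of the enone are attacked equally. Unchanged 2E acid is removed by the bicarbonate wash and can be resubmitted.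

Step 5
Reactants: 7 (7aRS)-4,4,7a-trimethyl-5,7a-dihydro-1-benzofuran-2,6(4H,7H)-dione
Product: 8 (2Z)-2-(2,6,6-trimethyl-4-oxocyclohex-2-en-1-ylidene)acetic acid
Conditions: 1,8-diazabicyclo[5.4.0]undec-7-ene (DBU, 1.1 equiv), CH2Cl2, 0 °C; then cold HCl (0.5 M aq) wash; used at once
Reagents that add atoms: none
Why: E1cB elimination of a β-acyloxy ketone (retro-oxa-Michael): the amidine base removes a C7 proton and the enolate expels the C7a carboxylate; because the lactone ring holds C3 and C7a cis across C3a, the carboxyl group can only emerge on the C7a side of C3=C3a, which is the 2Z geometry. A non-nucleophilic base avoids acyl attack, and cold, brief acidification limits re-closure, which would only return 7, itself a competent feed for step 6.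

Step 6
Reactants: 8 (2Z)-2-(2,6,6-trimethyl-4-oxocyclohex-2-en-1-ylidene)acetic acid
Product: 9 (6S,7aR)-6-hydroxy-4,4,7a-trimethyl-5,6,7,7a-tetrahydro-1-benzofuran-2(4H)-one (loliolide), via keto lactone 7 (not isolated)
Conditions: Re-face-selective ketoreductase (from panel screening), NADP+ (cat.), i-PrOH (10 vol %), KH2PO4/K2HPO4 buffer (0.1 M, pH 7.5), 30 °C
Reagents that add atoms: none
Why: Proposed new method: at pH 7.5 the carboxylate of 8 adds to C7a of its own enone (oxa-Michael, 5-exo-trig, forming the C7a–O1 bond and the lactone ring) to give racemic 7, and buffer base reverses this by removing a C7 proton and expelling the carboxylate (E1cB), so the two enantiomers of 7 exchange through achiral 8 while the enzyme transfers hydride from NADPH to C6 of the 7aR enantiomer only. The closest known reaction type is the dynamic kinetic resolution of β-aryloxy ketones of the chromanone kind, which racemise by retro-oxa-Michael and oxa-Michael steps during ketoreductase or transfer-hydrogenation reduction; what is new is a carboxylate as the reversible leaving group and a fully substituted β-carbon. C7a is controlled by the enzyme, which selects the 7aR lactone from the exchanging pair while the 7aS lactone returns to 8. C6 is controlled by Re-face hydride delivery, which in the 7aR lactone coincides with the equatorial trajectory left open by the syn-axial methyl groups on C4 and C7a and so should give the 6S alcohol cis to the C7a methyl. Three selectivities are needed: enantiomer selection (matched for 7aR, mismatched for 7aS, where the enzyme's face is the blocked axial one), facial selection at C6 (substrate bias and enzyme agree), and chemoselection for the saturated ketone of neutral 7 over the conjugated, less electrophilic carbonyl of anionic 8. Reductases that deliver this carbinol sense at the unhindered carbonyl of 3,3,5-trimethyl-substituted cyclohexanones are the first candidates for the panel. Once C6 is a carbinol no enolate can form, the lactone of 9 cannot open and both centres are fixed; isopropanol regenerates NADPH and is released as acetone.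

Step 7
Reactants: 9 (6S,7aR)-6-hydroxy-4,4,7a-trimethyl-5,6,7,7a-tetrahydro-1-benzofuran-2(4H)-one; 10 palmitoyl chloride (hexadecanoyl chloride)
Product: 11 (6S,7aR)-4,4,7a-trimethyl-2-oxo-2,4,5,6,7,7a-hexahydro-1-benzofuran-6-yl hexadecanoate ((−)-3-O-palmitoylloliolide)
Conditions: 10 (1.3 equiv), pyridine (3 equiv), 4-(dimethylamino)pyridine (10 mol %), CH2Cl2, 0 °C → rt
Reagents that add atoms: none
Why: Acylation of a secondary alcohol by an acid chloride under nucleophilic catalysis (N-acylpyridinium ion), which should overcome the shielding of the axial hydroxyl by the two syn-axial methyl groups. No bond to C6 or C7a is broken, so both stereocentres are retained, and the non-aqueous, weakly basic medium leaves the butenolide closed.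

## Compound list

1 | ketoisophorone (2,6,6-trimethylcyclohex-2-ene-1,4-dione) | CC1=CC(=O)CC(C)(C)C1=O | starting material
2 | 7,9,9-trimethyl-1,4-dioxaspiro[4.5]dec-6-en-8-one | CC1=CC2(CC(C)(C)C1=O)OCCO2 | intermediate
3 | ethoxyacetylene | CCOC#C | starting material
4 | (8RS)-8-(ethoxyethynyl)-7,9,9-trimethyl-1,4-dioxaspiro[4.5]dec-6-en-8-ol (racemic) | CCOC#CC1(O)C(C)=CC2(CC1(C)C)OCCO2 | intermediate
5 | ethyl 2-(2,6,6-trimethyl-4-oxocyclohex-2-en-1-ylidene)acetate (E/Z mixture, not isolated) | CCOC(=O)C=C1C(C)=CC(=O)CC1(C)C | intermediate
6 | 2-(2,6,6-trimethyl-4-oxocyclohex-2-en-1-ylidene)acetic acid (E/Z mixture) | OC(=O)C=C1C(C)=CC(=O)CC1(C)C | intermediate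
7 | (7aRS)-4,4,7a-trimethyl-5,7a-dihydro-1-benzofuran-2,6(4H,7H)-dione (racemic keto lactone) | O=C1CC(C)(C)C2=CC(=O)OC2(C)C1 | intermediate
8 | (2Z)-2-(2,6,6-trimethyl-4-oxocyclohex-2-en-1-ylidene)acetic acid | OC(=O)/C=C1\C(C)=CC(=O)CC1(C)C | intermediate
9 | (6S,7aR)-6-hydroxy-4,4,7a-trimethyl-5,6,7,7a-tetrahydro-1-benzofuran-2(4H)-one (loliolide) | O[C@H]1CC(C)(C)C2=CC(=O)O[C@]2(C)C1 | intermediate
10 | palmitoyl chloride | CCCCCCCCCCCCCCCC(=O)Cl | starting material
11 | (6S,7aR)-4,4,7a-trimethyl-2-oxo-2,4,5,6,7,7a-hexahydro-1-benzofuran-6-yl hexadecanoate ((−)-3-O-palmitoylloliolide) | CCCCCCCCCCCCCCCC(=O)O[C@H]1CC(C)(C)C2=CC(=O)O[C@]2(C)C1 | target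

## Step count and least certain steps

Total steps: 7. Longest linear sequence: 7 steps (1 to 11); 3 and 10 enter as purchased reagents.

**Step 6 (key step, proposed new method).** Two processes are most likely to fail. First, ring closure of the carboxylate onto the hindered, fully substituted C7a may be too slow, or the closed form too scarce, at a pH the enzyme tolerates, so that reduction starves. Second, the enzyme may discriminate poorly between the two enantiomers of the closed form, which differ only at a centre two atoms from the carbonyl, or may reduce the conjugated carbonyl of the open form.

The fallback uses known chemistry and replaces dynamic resolution by static resolution with recycling. It sets out from 7, in hand from step 4. Reduction with NaBH4 in MeOH at −20 °C (equatorial hydride delivery, chemoselective for the saturated ketone) should give the racemic cis hydroxy lactone, that is 9 together with its mirror image (6R,7aS)-loliolide F1. The enantiomers are separated by preparative chromatography on cellulose tris(3,5-dimethylphenylcarbamate), and the route is rejoined at 9. F1 need not be lost: Dess–Martin oxidation would give the (7aS)-keto lactone F2, which the base of step 5 opens to 8 and the acid of step 4 re-closes to racemic 7 for another pass.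

**Step 4.** The likely failure is incomplete geometric equilibration, or side reactions of the iodine and light system (α-iodination of the ketone, acid-promoted degradation), so that the 2E acid does not drain into the lactone.

The fallback avoids the geometric question by closing the lactone before the C3=C3a double bond exists. It sets out from 2.
- The lithium enolate of ethyl acetate (lithium diisopropylamide, THF, −78 °C) is added to give the β-hydroxy ester ethyl 2-(8-hydroxy-7,9,9-trimethyl-1,4-dioxaspiro[4.5]dec-6-en-8-yl)acetate F3.
- Saponification (LiOH) and acidification (aq HCl, THF) remove the dioxolane and let the freely rotating carboxymethyl arm add to C7a of the unveiled enone (5-exo-trig oxa-Michael). This should give the cis-fused hydroxy keto lactone (3aRS,7aRS)-3a-hydroxy-4,4,7a-trimethylhexahydro-1-benzofuran-2,6-dione F4.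
- Dehydration of the tertiary alcohol toward the acidic C3 hydrogens with SOCl2 and pyridine rejoins the route at 7.

**Step 3.** The likely failures are that the acid stage stops at hydration of the ynol ether (a β-hydroxy ester) without the 1,3-oxygen shift, or that saponification of the hindered conjugated ester is incomplete in the one-pot sequence. If hydration is what occurs, the material is the deketalised counterpart of F3 and can enter the step 4 fallback.

The fallback sets out from 2. Peterson olefination with the lithium enolate of ethyl (trimethylsilyl)acetate (lithium diisopropylamide, THF, −78 °C → rt) should give the ketal ester ethyl 2-(7,9,9-trimethyl-1,4-dioxaspiro[4.5]dec-6-en-8-ylidene)acetate F5 as an E/Z mixture. Aqueous HCl in THF (deketalisation to 5) and LiOH are then applied as separate operations, and the route is rejoined at 6.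

**Step 5.** The likely failure is partial re-closure of the free acid to 7 during acidification and concentration, or slow base-catalysed Z to E drift of the open form.

The fallback sets out from 7 and traps the open form. After the amidine base, MeI is added in the same flask to give methyl (2Z)-2-(2,6,6-trimethyl-4-oxocyclohex-2-en-1-ylidene)acetate F6, which cannot re-close and can be purified and checked for geometry. Saponification with LiOH in THF–water, followed by neutralisation to pH 7.5 with KH2PO4 only, returns 8 as its carboxylate in the buffer of step 6, so the route is rejoined at 8 without handling the free acid.

## Further compounds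

F1 | step 6 | (6R,7aS)-6-hydroxy-4,4,7a-trimethyl-5,6,7,7a-tetrahydro-1-benzofuran-2(4H)-one (mirror image of 9) | O[C@@H]1CC(C)(C)C2=CC(=O)O[C@@]2(C)C1
F2 | step 6 | (7aS)-4,4,7a-trimethyl-5,7a-dihydro-1-benzofuran-2,6(4H,7H)-dione | O=C1CC(C)(C)C2=CC(=O)O[C@@]2(C)C1
F3 | step 4 | ethyl 2-(8-hydroxy-7,9,9-trimethyl-1,4-dioxaspiro[4.5]dec-6-en-8-yl)acetate (racemic) | CCOC(=O)CC1(O)C(C)=CC2(CC1(C)C)OCCO2
F4 | step 4 | (3aRS,7aRS)-3a-hydroxy-4,4,7a-trimethylhexahydro-1-benzofuran-2,6-dione (racemic, cis-fused; one enantiomer drawn) | O=C1CC(C)(C)[C@]2(O)CC(=O)O[C@]2(C)C1
F5 | step 3 | ethyl 2-(7,9,9-trimethyl-1,4-dioxaspiro[4.5]dec-6-en-8-ylidene)acetate (E/Z mixture) | CCOC(=O)C=C1C(C)=CC2(CC1(C)C)OCCO2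
F6 | step 5 | methyl (2Z)-2-(2,6,6-trimethyl-4-oxocyclohex-2-en-1-ylidene)acetate | COC(=O)/C=C1\C(C)=CC(=O)CC1(C)C
A1 | alternative 1 | 4,4-dimethylheptane-2,6-dione | CC(=O)CC(C)(C)CC(C)=O
A2 | alternative 1 | (S)-3-hydroxy-3,5,5-trimethylcyclohexan-1-one | O=C1CC(C)(C)C[C@](C)(O)C1
A3 | alternative 1 | isophorone (3,5,5-trimethylcyclohex-2-en-1-one) | CC1=CC(=O)CC(C)(C)C1
A4 | alternative 2 | (4R)-4-(tert-butyldimethylsilyloxy)-N,N,2,6,6-pentamethyloct-7-ynamide (either C2 epimer) | CC(C)(C)[Si](C)(C)O[C@H](CC(C)C(=O)N(C)C)CC(C)(C)C#C
A5 | alternative 2 | (1R,3S)-3-(tert-butyldimethylsilyloxy)-1,5,5-trimethylbicyclo[4.2.0]oct-6-en-8-one | CC(C)(C)[Si](C)(C)O[C@H]1CC(C)(C)C2=CC(=O)[C@]2(C)C1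
A6 | alternative 2 | (1R,3R)-3-(tert-butyldimethylsilyloxy)-1,5,5-trimethylbicyclo[4.2.0]oct-6-en-8-one | CC(C)(C)[Si](C)(C)O[C@@H]1CC(C)(C)C2=CC(=O)[C@]2(C)C1
A7 | alternative 3 | (6S)-4,4-dimethyl-2-oxo-2,4,5,6,7,7a-hexahydro-1-benzofuran-6-yl bromoacetate (either C7a epimer) | O=C(CBr)O[C@H]1CC(C)(C)C2=CC(=O)OC2C1
A8 | alternative 3 | (6S,7aS)-7a-(carboxymethyl)-6-hydroxy-4,4-dimethyl-5,6,7,7a-tetrahydro-1-benzofuran-2(4H)-one 6-lactone | O3[C@H]1CC(C)(C)C2=CC(=O)O[C@]2(CC3=O)C1
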